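## Retrosynthetic overview

1. Feature: in 15 the tertiary hydroxyl on Cb of the cyclopentane (ring B; Ca = CH bearing isopropenyl, Cb = C(CH3)OH, Cc = CH bearing the CH2 link) and the enol oxygen on C2 of the six-membered triketone (ring A; C1 bears the CH2 link, C3 is the methyl/prenyl quaternary carbon, C5 bears the acyl group) are joined by C1–CH2–Cc, so 15 is the hydrate of a dihydropyran O–C2=C1–CH2–Cc–Cb.
2. 15 ⇐ 14 by hydroxide opening of that pyran at C2 (vinylogous ester, Cb–O kept); 14 ⇐ 11 by dearomative prenylation at C3; 11 ⇐ 10 by reduction of the chromene C=C (sets Cc).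
3. 10 ⇐ 8 + 4: Knoevenagel condensation at C1, then oxa-6π closure of the quinone methide, makes C1–CH, O–Cb, the pyran ring and Cb.
4. 4 ⇐ (R)-limonene 1 (ozonolysis, aldol condensation); 8 ⇐ 2,4,6-trihydroxytoluene 7 + (S)-2-methylbutanoyl chloride 6.
5. Ring order: ring B, then the pyran fused onto aromatic ring A, then dearomatisation of ring A; the pyran is opened last.

Key step: step 5

Locants: 10, 11 and 14 are named as cyclopenta[b]chromenes (C1 = Ca, C3a = Cb, O4, C4a = ring A C2, C5 = ring A C3, C8a = ring A C1, C9 = the linking carbon, C9a = Cc).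

The ligand antipode meant in step 8 is the one matched to the required face of C5; which of the two that is cannot be predicted with confidence.

## Route

Step 1
Reactants: 1 (R)-limonene
Product: 3 (3R)-6-oxo-3-(prop-1-en-2-yl)heptanal, via limonene ring ozonide 2 (not isolated)
Conditions: O3 (1 equiv, to consumption of 1), CH2Cl2, −78 °C; then PPh3, −78 °C → rt
Reagents that add atoms: ozone, O=[O+][O-]
Why: Ozonolysis with reductive work-up, in which the electron-richer trisubstituted ring alkene reacts much faster than the 1,1-disubstituted isopropenyl group when ozone is limited, and the stereocentre of limonene is not touched.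

Step 2
Reactants: 3 (3R)-6-oxo-3-(prop-1-en-2-yl)heptanal
Product: 4 (S)-2-methyl-5-(prop-1-en-2-yl)cyclopent-1-ene-1-carbaldehyde
Conditions: piperidine (0.2 equiv), AcOH (0.2 equiv), PhMe, 80 °C, Dean–Stark
Reagents that add atoms: none
Why: Intramolecular aldol condensation under enamine catalysis: the aldehyde enamine adds to the methyl ketone in a 5-exo-trig closure and dehydration gives the conjugated cyclopentenecarbaldehyde (ring B), while Ca, which is not in an acidic position of either carbonyl compound, keeps its configuration.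

Step 3
Reactants: 5 (S)-2-methylbutanoic acid
Product: 6 (S)-2-methylbutanoyl chloride
Conditions: (COCl)2, DMF (cat.), CH2Cl2, 0 °C → rt; concentrate
Reagents that add atoms: oxalyl chloride, ClC(=O)C(=O)Cl
Why: Acid chloride formation through the Vilsmeier-type chloroiminium salt at low temperature without base, conditions under which the α-stereocentre is not enolised.

Step 4
Reactants: 7 2,4,6-trihydroxytoluene; 6 (S)-2-methylbutanoyl chloride
Product: 8 (S)-2-methyl-1-(2,4,6-trihydroxy-3-methylphenyl)butan-1-one
Conditions: AlCl3 (4 equiv), PhNO2/CH2Cl2, 0 °C → rt; then 1 M HCl, 0 °C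
Reagents that add atoms: none
Why: Friedel–Crafts C-acylation, in which the two free ring positions of 7 are equivalent and the first acyl group deactivates the ring towards a second; low temperature should limit enolisation of the α-stereocentre, whose integrity would be checked by chiral HPLC.

Step 5
Reactants: 8 (S)-2-methyl-1-(2,4,6-trihydroxy-3-methylphenyl)butan-1-one; 4 (S)-2-methyl-5-(prop-1-en-2-yl)cyclopent-1-ene-1-carbaldehyde
Product: 10 1-[(1S,3aR)-6,8-dihydroxy-3a,5-dimethyl-1-(prop-1-en-2-yl)-1,2,3,3a-tetrahydrocyclopenta[b]chromen-7-yl]-(2S)-2-methylbutan-1-one, via ortho-quinone methide 9 (not isolated)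
Conditions: ethylenediammonium diacetate (20 mol %), PhMe, 110 °C
Reagents that add atoms: none
Why: This is the formal [3+3] annulation of a phloroglucinol with an α,β-unsaturated aldehyde (Knoevenagel condensation followed by oxa-6π electrocyclization), the standard way from citral-type enals to 2H-chromenes. The diammonium salt turns 4 into its iminium ion, C1 of 8 (the only unsubstituted ring carbon) adds to the iminium carbon, and loss of the amine gives the ortho-quinone methide 9, a 1-oxatriene O=C2–C1=CH–Cc=Cb. The pyran ring closes by thermal disrotatory 6π electrocyclization in which the C2 oxygen bonds to the fully substituted Cb, and rearomatisation of ring A drives the closure. Cb, the one new stereocentre, is controlled by Ca of the same five-membered ring: the isopropenyl group, pseudoaxial to avoid the methine hydrogen of the quinone methide, blocks its own face of the cyclopentene, so oxygen should enter trans to it. Site selectivity needs no further control, because the aldehyde carbon ties the oxatriene to the ring alkene and leaves isopropenyl outside it, and closure through the C2 oxygen (para to the acyl group and not held in its hydrogen-bond chelate) is expected to prevail over closure through the C6 oxygen. The regioisomer from the C6 oxygen has the same C1–CH and O–Cb bonds and would converge on 15 by the same three steps, and the minor Cb epimer is removed by chromatography.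

Step 6
Reactants: 10 1-[(1S,3aR)-6,8-dihydroxy-3a,5-dimethyl-1-(prop-1-en-2-yl)-1,2,3,3a-tetrahydrocyclopenta[b]chromen-7-yl]-(2S)-2-methylbutan-1-one
Product: 11 1-[(1R,3aR,9aS)-6,8-dihydroxy-3a,5-dimethyl-1-(prop-1-en-2-yl)-1,2,3,3a,9,9a-hexahydrocyclopenta[b]chromen-7-yl]-(2S)-2-methylbutan-1-one
Conditions: Et3SiH (3 equiv), CF3CO2H (5 equiv), CH2Cl2, −40 → 0 °C; then aq. NaHCO3
Reagents that add atoms: none
Why: Ionic hydrogenation: the C9=C9a bond, conjugated to the trioxygenated ring, should be protonated at Cc far faster than isopropenyl, and the resulting C9 cation takes hydride from Et3SiH at a carbon that is not stereogenic; Cc is set in the protonation, which is late and reversible and so should favour the less strained cis-fused cation (H cis to the angular methyl, CH2 trans to the neighbouring isopropenyl).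

Step 7
Reactants: 12 prenol
Product: 13 methyl 3-methylbut-2-en-1-yl carbonate
Conditions: ClCO2Me, pyridine, CH2Cl2, 0 °C → rt
Reagents that add atoms: methyl chloroformate, COC(=O)Cl
Why: Acylation of a primary allylic alcohol with a chloroformate in the presence of pyridine (carbonate formation).

Step 8
Reactants: 11 1-[(1R,3aR,9aS)-6,8-dihydroxy-3a,5-dimethyl-1-(prop-1-en-2-yl)-1,2,3,3a,9,9a-hexahydrocyclopenta[b]chromen-7-yl]-(2S)-2-methylbutan-1-one; 13 methyl 3-methylbut-2-en-1-yl carbonate
Product: 14 (1R,3aR,5R,9aS)-8-hydroxy-3a,5-dimethyl-7-[(2S)-2-methylbutanoyl]-5-(3-methylbut-2-en-1-yl)-1-(prop-1-en-2-yl)-1,2,3,3a,9,9a-hexahydrocyclopenta[b]chromen-6(5H)-one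
Conditions: Pd2(dba)3·CHCl3 (2.5 mol %), trans-N,N'-(cyclohexane-1,2-diyl)bis[2-(diphenylphosphanyl)benzamide] (7.5 mol %; ligand antipode chosen for the 5R product), THF, 0 °C → rt
Reagents that add atoms: none
Why: Tsuji–Trost asymmetric allylic alkylation used as a dearomatisation: the phenoxide of 11, formed by the methoxide released from 13, attacks the unsubstituted terminus of the π-prenyl palladium complex through C5, which is less hindered than the ring-fusion carbon C8a, while O-prenylation is reversible under the catalysis; the chiral ligand, not the remote Cb, selects the face syn to the cyclopentane ring and so sets the quaternary centre.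

Step 9
Reactants: 14 (1R,3aR,5R,9aS)-8-hydroxy-3a,5-dimethyl-7-[(2S)-2-methylbutanoyl]-5-(3-methylbut-2-en-1-yl)-1-(prop-1-en-2-yl)-1,2,3,3a,9,9a-hexahydrocyclopenta[b]chromen-6(5H)-one
Product: 15 (6R)-3,5-dihydroxy-4-{[(1S,2R,5R)-2-hydroxy-2-methyl-5-(prop-1-en-2-yl)cyclopentyl]methyl}-6-methyl-2-[(2S)-2-methylbutanoyl]-6-(3-methylbut-2-en-1-yl)cyclohexa-2,4-dien-1-one
Conditions: LiOH·H2O (10 equiv), 1,4-dioxane/H2O (2:1), 80 °C; then 1 M HCl to pH 3, 0 °C
Reagents that add atoms: lithium hydroxide, [Li+].[OH-]
Why: Saponification of a vinylogous ester by addition–elimination: hydroxide adds to C4a (ring A C2) and the tetrahedral intermediate expels the tertiary alkoxide of Cb, so the C2–O bond is broken and Cb keeps its configuration, and the doubly deprotonated triketone that results should resist reclosure until the cold, mildly acidic work-up.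

## Compound list

1 | (R)-limonene | CC1=CC[C@@H](CC1)C(C)=C | starting material
2 | limonene ring ozonide: 1-methyl-4-(prop-1-en-2-yl)-7,8,9-trioxabicyclo[4.2.1]nonane, (R) at the isopropenyl-bearing carbon, mixture at the trioxolane carbons | CC12CC[C@@H](C(C)=C)CC(O1)OO2 | intermediate
3 | (3R)-6-oxo-3-(prop-1-en-2-yl)heptanal | O=CC[C@@H](CCC(C)=O)C(C)=C | intermediate
4 | (S)-2-methyl-5-(prop-1-en-2-yl)cyclopent-1-ene-1-carbaldehyde | C=C(C)[C@@H]1CCC(C)=C1C=O | intermediate
5 | (S)-2-methylbutanoic acid | CC[C@H](C)C(=O)O | starting material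
6 | (S)-2-methylbutanoyl chloride | CC[C@H](C)C(=O)Cl | intermediate
7 | 2,4,6-trihydroxytoluene | Cc1c(O)cc(O)cc1O | starting material
8 | (S)-2-methyl-1-(2,4,6-trihydroxy-3-methylphenyl)butan-1-one | CC[C@H](C)C(=O)c1c(O)cc(O)c(C)c1O | intermediate
9 | ortho-quinone methide: ring A with C2=O and exocyclic C1=CH carrying the (5S)-2-methyl-5-(prop-1-en-2-yl)cyclopent-1-en-1-yl group syn to the C2 carbonyl | C=C(C)[C@@H]1CCC(C)=C1/C=C1\C(=O)C(C)=C(O)C(C(=O)[C@@H](C)CC)=C1O | intermediate
10 | 1-[(1S,3aR)-6,8-dihydroxy-3a,5-dimethyl-1-(prop-1-en-2-yl)-1,2,3,3a-tetrahydrocyclopenta[b]chromen-7-yl]-(2S)-2-methylbutan-1-one (ether oxygen on Cb trans to isopropenyl) | C=C(C)[C@@H]1CC[C@@]2(C)Oc3c(C)c(O)c(C(=O)[C@@H](C)CC)c(O)c3C=C12 | intermediate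
11 | 1-[(1R,3aR,9aS)-6,8-dihydroxy-3a,5-dimethyl-1-(prop-1-en-2-yl)-1,2,3,3a,9,9a-hexahydrocyclopenta[b]chromen-7-yl]-(2S)-2-methylbutan-1-one (cis ring fusion, C9 trans to isopropenyl) | C=C(C)[C@@H]1CC[C@@]2(C)Oc3c(C)c(O)c(C(=O)[C@@H](C)CC)c(O)c3C[C@@H]12 | intermediate
12 | prenol (3-methylbut-2-en-1-ol) | CC(C)=CCO | starting material
13 | methyl 3-methylbut-2-en-1-yl carbonate | COC(=O)OCC=C(C)C | intermediate
14 | (1R,3aR,5R,9aS)-8-hydroxy-3a,5-dimethyl-7-[(2S)-2-methylbutanoyl]-5-(3-methylbut-2-en-1-yl)-1-(prop-1-en-2-yl)-1,2,3,3a,9,9a-hexahydrocyclopenta[b]chromen-6(5H)-one | C=C(C)[C@@H]1CC[C@@]2(C)OC3=C(C[C@@H]12)C(O)=C(C(=O)[C@@H](C)CC)C(=O)[C@]3(C)CC=C(C)C | intermediate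
15 | (6R)-3,5-dihydroxy-4-{[(1S,2R,5R)-2-hydroxy-2-methyl-5-(prop-1-en-2-yl)cyclopentyl]methyl}-6-methyl-2-[(2S)-2-methylbutanoyl]-6-(3-methylbut-2-en-1-yl)cyclohexa-2,4-dien-1-one (CNP0299585.2) | C=C(C)[C@@H]1CC[C@@](C)(O)[C@H]1CC1=C(O)[C@@](C)(CC=C(C)C)C(=O)C(C(=O)[C@@H](C)CC)=C1O | target

## Step count and risks

Total step count: 9. Longest linear sequence: 6 (steps 1, 2, 5, 6, 8, 9; the branch through steps 3 and 4 is equally long).

Steps most likely to fail:

**Step 6 (ionic hydrogenation).** Protonation of the isopropenyl group (trifluoroacetate addition, reduction to isopropyl, or capture by the C8 hydroxyl) and reduction of the aryl ketone may compete with protonation of the chromene. Kinetic protonation of Cc from the unhindered face would give the trans-fused epimer.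
Fallback: it sets out from 4 and comes back at 11, with the isopropenyl group masked before the annulation.
- Radical anti-Markovnikov addition of thiophenol to 4 (AIBN, PhMe, 80 °C) would give the sulfide enal (5S)-2-methyl-5-[1-(phenylsulfanyl)propan-2-yl]cyclopent-1-ene-1-carbaldehyde F1, as side-chain epimers of no consequence.
- Annulation with 8 under the conditions of step 5 would give the sulfide chromene F2.
- Ionic hydrogenation can then be run with more acid and for longer, so that Cc equilibrates, and would give the sulfide chromane F3.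
- mCPBA (1 equiv, CH2Cl2, −78 °C) would give the sulfoxide F4. Its thermal syn-elimination (PhMe, 110 °C, P(OMe)3 as trap) can form only the 1,1-disubstituted alkene and returns 11.

**Step 8 (dearomative prenylation).** Alkylation may go to C8a or to oxygen, a second prenylation may follow, and the catalyst may be mismatched with the substrate, so that both faces of C5 react.
Fallback: it sets out from 11 and comes back at 14. Direct C-alkylation of the sodium phenoxide with prenyl bromide (NaOMe, MeOH, 0 °C), the classical dearomatising alkylation of alkylated acylphloroglucinols, needs no catalyst–substrate matching. It should give 14 together with its C5 epimer F5, and 14 would be isolated by preparative HPLC.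

**Step 5 (key annulation).** The hindered, fully substituted enal may condense slowly while the amine degrades it, and oxygen may add to both faces of Cb.
Fallback: it sets out from 4 and 8 and comes back at 11, bypassing 10 and step 6.
- Luche reduction of 4 (NaBH4, CeCl3·7H2O, MeOH, 0 °C) would give the allylic alcohol [(5S)-2-methyl-5-(prop-1-en-2-yl)cyclopent-1-en-1-yl]methanol F6.
- With BF3·OEt2 (CH2Cl2, −20 → 0 °C) F6 should ionise to the allyl cation and alkylate C1 of 8 through its CH2 terminus (Friedel–Crafts allylation, as in chroman syntheses from phenols and allylic alcohols), giving the C-allylated phloroglucinol F7.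
- The same acid would protonate the tetrasubstituted alkene of F7 at Cc, and the C2 hydroxyl would capture the Cb cation. The pyran then closes at the chromane level under control by product stability (cis fusion, CH2 trans to isopropenyl).

## Further compounds

F1 | step 6 | (5S)-2-methyl-5-[1-(phenylsulfanyl)propan-2-yl]cyclopent-1-ene-1-carbaldehyde (side-chain epimers) | CC(CSc1ccccc1)[C@@H]1CCC(C)=C1C=O
F2 | step 6 | analogue of 10 with 1-(phenylsulfanyl)propan-2-yl in place of isopropenyl | CC(CSc1ccccc1)[C@@H]1CC[C@@]2(C)Oc3c(C)c(O)c(C(=O)[C@@H](C)CC)c(O)c3C=C12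
F3 | step 6 | analogue of 11 with 1-(phenylsulfanyl)propan-2-yl in place of isopropenyl | CC(CSc1ccccc1)[C@@H]1CC[C@@]2(C)Oc3c(C)c(O)c(C(=O)[C@@H](C)CC)c(O)c3C[C@@H]12
F4 | step 6 | analogue of 11 with 1-(phenylsulfinyl)propan-2-yl in place of isopropenyl | CC(CS(=O)c1ccccc1)[C@@H]1CC[C@@]2(C)Oc3c(C)c(O)c(C(=O)[C@@H](C)CC)c(O)c3C[C@@H]12
F5 | step 8 | (1R,3aR,5S,9aS) epimer of 14 (C5 epimer) | C=C(C)[C@@H]1CC[C@@]2(C)OC3=C(C[C@@H]12)C(O)=C(C(=O)[C@@H](C)CC)C(=O)[C@@]3(C)CC=C(C)C
F6 | step 5 | [(5S)-2-methyl-5-(prop-1-en-2-yl)cyclopent-1-en-1-yl]methanol | C=C(C)[C@@H]1CCC(C)=C1CO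
F7 | step 5 | (2S)-2-methyl-1-(2,4,6-trihydroxy-3-methyl-5-{[(5S)-2-methyl-5-(prop-1-en-2-yl)cyclopent-1-en-1-yl]methyl}phenyl)butan-1-one | C=C(C)[C@@H]1CCC(C)=C1Cc1c(O)c(C)c(O)c(C(=O)[C@@H](C)CC)c1O
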